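**Retrosynthetic overview**

1. Numbering: C1–C15 as in eudesmanes (C1 ketone, C2 and C5 bridgeheads, C3=C4, C6–O, C10 quaternary); C1′H2 (on C5) and C2′H (on C2) form the bridge that carries the 6-methylhepta-1,5-dien-2-yl chain. The enabling feature is the C3=C4 double bond between the bridgeheads C2 and C5 of the bicyclo[2.2.2]oct-5-en-2-one: it is a Diels–Alder retron, so the cyclohexenone ring C1–C2–C3–C4–C5–C10 is cut at C1–C2 and C5–C10.
2. That leaves ring C2–C3–C4–C5–C1′–C2′ as an α-phellandrene-type cyclohexa-1,3-diene, C10=C1 as a nitroalkene (ketene equivalent, Nef reaction gives the C1 ketone) and C6–C9 with the finished trans-lactone as tether. One intramolecular Diels–Alder reaction closes ring B and the bridged cyclohexenone ring together and sets C2, C5 and C10.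
3. The diene comes from an enone (kinetic dienyl triflate, reduction). The lactone triad C6/C7/C11 comes from a butenolide (anti cuprate-type addition, anti methylation). C6 comes from a vinylogous Mukaiyama–Michael addition to a carvone-type enone, so every stereocentre is relayed from the one bought centre C2′.
4. The side chain is grown first on (S)-carvone: allylic chlorination, allyl–allyl coupling, cross-metathesis.
5. Ring order: carbocycle C2–C5/C1′/C2′ (carvone) → γ-lactone → ring B and the cyclohexenone ring C1–C2–C3–C4–C5–C10 in the same, last ring-forming step.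

Key step: step 13

Assumption: the E and Z isomers of the nitroalkene formed in step 12 are carried on together, since C1 becomes a carbonyl carbon in step 14; the SMILES show the E isomer.

**Route**

Step 1
Reactants: 1 (S)-(+)-carvone
Product: 2 (5S)-5-(3-chloroprop-1-en-2-yl)-2-methylcyclohex-2-en-1-one
Conditions: Ca(OCl)2, CO2 (dry ice), CH2Cl2/H2O, 0 °C
Reagents that add atoms: calcium hypochlorite, [Ca+2].[O-]Cl.[O-]Cl
Why: Ene-type allylic chlorination by hypochlorous acid attacks only the electron-rich 1,1-disubstituted alkene (the enone alkene is deactivated), so the bought stereocentre is untouched.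

Step 2
Reactants: 2 (5S)-5-(3-chloroprop-1-en-2-yl)-2-methylcyclohex-2-en-1-one
Product: 3 (5S)-5-(hexa-1,5-dien-2-yl)-2-methylcyclohex-2-en-1-one
Conditions: allylB(pin) (1.5 equiv), Pd(PPh3)4 (5 mol %), CsF (3 equiv), THF, 60 °C
Reagents that add atoms: allylboronic acid pinacol ester, C=CCB1OC(C)(C)C(C)(C)O1
Why: Palladium-catalysed allyl–allyl cross-coupling through a 2-substituted π-allyl complex whose termini are equivalent, as are those of the allyl nucleophile, so only one constitution can form and the enone is left alone.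

Step 3
Reactants: 3 (5S)-5-(hexa-1,5-dien-2-yl)-2-methylcyclohex-2-en-1-one
Product: 4 (5S)-2-methyl-5-(6-methylhepta-1,5-dien-2-yl)cyclohex-2-en-1-one
Conditions: second-generation Grubbs catalyst (5 mol %), 2-methyl-2-butene/CH2Cl2 (1:1), 40 °C
Reagents that add atoms: 2-methyl-2-butene, CC=C(C)C
Why: Olefin cross-metathesis with 2-methyl-2-butene converts only the monosubstituted terminal alkene into the prenyl-type alkene, the 1,1-disubstituted alkene and the enone being far less reactive toward the ruthenium carbene.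

Step 4
Reactants: 4 (5S)-2-methyl-5-(6-methylhepta-1,5-dien-2-yl)cyclohex-2-en-1-one; 5 tert-butyl(furan-2-yloxy)dimethylsilane
Product: 6 (5S)-5-[(1S,5S)-3-{[tert-butyl(dimethyl)silyl]oxy}-2-methyl-5-(6-methylhepta-1,5-dien-2-yl)cyclohex-2-en-1-yl]furan-2(5H)-one
Conditions: TBSOTf (10 mol %), CH2Cl2, −78 °C
Reagents that add atoms: none
Why: Vinylogous Mukaiyama–Michael addition in which the furan γ-carbon adds axially to the enone β-carbon (C5 of the target) anti to the side chain, the silyl group passes to the enolate oxygen, and a compact Diels–Alder-like (endo) approach should set the butenolide carbon C6 as drawn.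

Step 5
Reactants: 6 (silyl enol ether butenolide); 7 2-(2-bromoethyl)-2-methyl-1,3-dioxolane
Product: 10 (4S,5S)-5-[(1S,5S)-3-{[tert-butyl(dimethyl)silyl]oxy}-2-methyl-5-(6-methylhepta-1,5-dien-2-yl)cyclohex-2-en-1-yl]-4-[2-(2-methyl-1,3-dioxolan-2-yl)ethyl]oxolan-2-one, via Grignard reagent 8 (not isolated), via magnesium enolate 9 (not isolated)
Conditions: 7, Mg, THF, 25 °C; then CuBr·SMe2 (10 mol %), 6, THF, −78 to −40 °C; then H2O (pH 7 buffer)
Reagents that add atoms: none
Why: Copper-catalysed conjugate addition of the Grignard reagent to the butenolide occurs anti to the bulky C6 substituent and gives the 6,7-trans lactone, the silyl enol ether and the alkenes being inert to the organocopper species.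

Step 6
Reactants: 10 (trans-4,5-disubstituted lactone)
Product: 12 (3S,4S,5S)-5-[(1S,5S)-3-{[tert-butyl(dimethyl)silyl]oxy}-2-methyl-5-(6-methylhepta-1,5-dien-2-yl)cyclohex-2-en-1-yl]-3-methyl-4-[2-(2-methyl-1,3-dioxolan-2-yl)ethyl]oxolan-2-one, via lithium enolate 11 (not isolated)
Conditions: LiN(i-Pr)2 (LDA, 1.1 equiv), THF, −78 °C; MeI, −78 to −30 °C
Reagents that add atoms: iodomethane, CI
Why: Alkylation of the lactone enolate takes place anti to the adjacent C7 substituent and gives the all-trans lactone, which is also the thermodynamically preferred C11 epimer.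

Step 7
Reactants: 12 (all-trans lactone silyl enol ether)
Product: 13 (5S)-2-methyl-5-(6-methylhepta-1,5-dien-2-yl)-3-{(2S,3S,4S)-4-methyl-3-[2-(2-methyl-1,3-dioxolan-2-yl)ethyl]-5-oxooxolan-2-yl}cyclohex-2-en-1-one
Conditions: Pd(OAc)2 (1.1 equiv), MeCN, 25–40 °C
Reagents that add atoms: none
Why: Saegusa–Ito oxidation of the regiodefined silyl enol ether (palladium enolate, then β-hydride elimination of the ring hydrogen at C5) gives the conjugated tetrasubstituted enone and erases the auxiliary centre C5 after it has relayed chirality from C2′ to C6.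

Step 8
Reactants: 13 (enone lactone)
Product: 15 (3S,4S,5S)-3-methyl-4-[2-(2-methyl-1,3-dioxolan-2-yl)ethyl]-5-[(5S)-2-methyl-5-(6-methylhepta-1,5-dien-2-yl)-3-(trifluoromethanesulfonyloxy)cyclohexa-1,3-dien-1-yl]oxolan-2-one, via potassium dienolate 14 (not isolated)
Conditions: KN(SiMe3)2 (KHMDS, 1.05 equiv), THF, −78 °C; PhNTf2, −78 to 0 °C
Reagents that add atoms: N-phenylbis(trifluoromethanesulfonimide), O=S(=O)(N(c1ccccc1)S(=O)(=O)C(F)(F)F)C(F)(F)F
Why: Kinetic deprotonation at the α′ carbon (C2 of the target) gives the cross-conjugated dienolate (the ketone is more acidic than the lactone and γ-deprotonation is slower), and O-triflation fixes the C2=C3–C4=C5 diene.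

Step 9
Reactants: 15 (dienyl triflate)
Product: 16 (3S,4S,5S)-3-methyl-4-[2-(2-methyl-1,3-dioxolan-2-yl)ethyl]-5-[(5S)-2-methyl-5-(6-methylhepta-1,5-dien-2-yl)cyclohexa-1,3-dien-1-yl]oxolan-2-one
Conditions: Pd(OAc)2 (5 mol %), PPh3 (10 mol %), HCO2H (2 equiv), Bu3N (3 equiv), DMF, 50 °C
Reagents that add atoms: none
Why: Palladium-catalysed formate reduction of the enol triflate (oxidative addition, formate exchange, decarboxylation, reductive elimination) replaces OTf by H without moving the diene, giving the α-phellandrene-type cyclohexa-1,3-diene.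

Step 10
Reactants: 16 (diene lactone ketal)
Product: 17 (3S,4S,5S)-3-methyl-5-[(5S)-2-methyl-5-(6-methylhepta-1,5-dien-2-yl)cyclohexa-1,3-dien-1-yl]-4-(3-oxobutyl)oxolan-2-one
Conditions: PPTS (0.2 equiv), acetone/H2O (10:1), 40 °C
Reagents that add atoms: water, O
Why: Mild acid-catalysed hydrolysis of the dioxolane frees the methyl ketone under conditions that should leave the lactone and the diene alone.

Step 11
Reactants: 17 (diene lactone methyl ketone)
Product: 18 (3S,4S,5S)-4-(3-hydroxy-3-methyl-4-nitrobutyl)-3-methyl-5-[(5S)-2-methyl-5-(6-methylhepta-1,5-dien-2-yl)cyclohexa-1,3-dien-1-yl]oxolan-2-one (both carbinol epimers)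
Conditions: CH3NO2 (solvent), 1,1,3,3-tetramethylguanidine (0.2 equiv), 25 °C
Reagents that add atoms: nitromethane, C[N+](=O)[O-]
Why: Guanidine-catalysed Henry (nitroaldol) addition to the methyl ketone, pushed by the large excess of nitromethane, gives the tertiary β-nitro alcohol as an inconsequential epimer mixture.

Step 12
Reactants: 18 (β-nitro alcohol)
Product: 20 (3S,4S,5S)-3-methyl-4-[(3E)-3-methyl-4-nitrobut-3-en-1-yl]-5-[(5S)-2-methyl-5-(6-methylhepta-1,5-dien-2-yl)cyclohexa-1,3-dien-1-yl]oxolan-2-one, via trifluoroacetate 19 (not isolated)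
Conditions: (CF3CO)2O (1.2 equiv), Et3N (2.5 equiv), CH2Cl2, −20 to 0 °C
Reagents that add atoms: none
Why: Acylation of the tertiary alcohol and E1cB elimination through the nitronate give the conjugated nitroalkene under kinetic control, and its geometry does not matter for the final product.

Step 13
Reactants: 20 (diene nitroalkene)
Product: 21 nitro cycloadduct (1R; the target with H and a nitro group on the ketone carbon in place of its oxygen; nitro group syn to the bridge that carries the side chain)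
Conditions: PhMe (0.01 M), BHT (5 mol %), 105 °C, sealed tube
Reagents that add atoms: none
Why: Thermal, concerted but asynchronous intramolecular [4+2] cycloaddition in which the C2=C3–C4=C5 diene of the cyclohexadiene reacts with the C10=C1 nitroalkene, a ketene equivalent, forming C5–C10 and C2–C1. The closest known reactions are the thermal intramolecular Diels–Alder reactions of nitroalkenes and those of cyclohexa-1,3-dienes that carry the dienophile tether on a diene terminus and give bicyclo[2.2.2]octenes. Ring B closes at C5–C10 through the four-carbon tether C6–C9 in a chair that keeps the trans-lactone bonds at C6 and C7 equatorial, and the bridged cyclohexene ring C1–C2–C3–C4–C5–C10 closes when C1 bonds to the far diene terminus C2. C5 and C2 are set by addition to the diene face anti to the side chain at C2′ (the α-phellandrene pattern), and C10 by the chair tether, which places C9 under the diene and the methyl group toward the C1′–C2′ bridge, while the configuration at C1 is irrelevant. The step needs π-facial selectivity, which the C2′ substituent next to the bond-forming carbon C2 should secure, and on that face the lactone stereocentres make the chair with the tether under the diene the low-energy one. The two quaternary centres C5 and C10 can be joined because bond formation is pericyclic, intramolecular and activated by the nitro group.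

Step 14
Reactants: 21 (nitro cycloadduct)
Product: 23 CNP0385704.1 (target; 2S,5R,6S,7S,10R,11S,2′S in the numbering above), via potassium nitronate 22 (not isolated)
Conditions: t-BuOK (1.1 equiv), THF, 0 °C; then TiCl3 (aq., 4.5 equiv), NH4OAc, THF/H2O, 25 °C
Reagents that add atoms: water, O
Why: The reductive Nef reaction reduces the nitronate with TiCl3 to the imine, whose hydrolysis gives the non-enolisable C1 ketone without touching the lactone or the three alkenes.

**Compound list**

1 | (S)-(+)-carvone, (5S)-2-methyl-5-(prop-1-en-2-yl)cyclohex-2-en-1-one | CC1=CC[C@@H](CC1=O)C(C)=C | starting material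
2 | (5S)-5-(3-chloroprop-1-en-2-yl)-2-methylcyclohex-2-en-1-one | CC1=CC[C@@H](CC1=O)C(=C)CCl | intermediate
3 | (5S)-5-(hexa-1,5-dien-2-yl)-2-methylcyclohex-2-en-1-one | CC1=CC[C@@H](CC1=O)C(=C)CCC=C | intermediate
4 | (5S)-2-methyl-5-(6-methylhepta-1,5-dien-2-yl)cyclohex-2-en-1-one | CC1=CC[C@@H](CC1=O)C(=C)CCC=C(C)C | intermediate
5 | tert-butyl(furan-2-yloxy)dimethylsilane | CC(C)(C)[Si](C)(C)Oc1ccco1 | starting material
6 | (5S)-5-[(1S,5S)-3-{[tert-butyl(dimethyl)silyl]oxy}-2-methyl-5-(6-methylhepta-1,5-dien-2-yl)cyclohex-2-en-1-yl]furan-2(5H)-one | C=C(CCC=C(C)C)[C@H]1C[C@H]([C@H]2OC(=O)C=C2)C(C)=C(O[Si](C)(C)C(C)(C)C)C1 | intermediate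
7 | 2-(2-bromoethyl)-2-methyl-1,3-dioxolane | CC1(CCBr)OCCO1 | starting material
8 | [2-(2-methyl-1,3-dioxolan-2-yl)ethyl]magnesium bromide (not isolated) | CC1(CC[Mg]Br)OCCO1 | intermediate
9 | bromomagnesium enolate of lactone 10 (not isolated) | C=C(CCC=C(C)C)[C@H]1C[C@H]([C@H]2OC(O[Mg]Br)=C[C@@H]2CCC3(C)OCCO3)C(C)=C(O[Si](C)(C)C(C)(C)C)C1 | intermediate
10 | (4S,5S)-5-[(1S,5S)-3-{[tert-butyl(dimethyl)silyl]oxy}-2-methyl-5-(6-methylhepta-1,5-dien-2-yl)cyclohex-2-en-1-yl]-4-[2-(2-methyl-1,3-dioxolan-2-yl)ethyl]oxolan-2-one | C=C(CCC=C(C)C)[C@H]1C[C@H]([C@H]2OC(=O)C[C@@H]2CCC3(C)OCCO3)C(C)=C(O[Si](C)(C)C(C)(C)C)C1 | intermediate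
11 | lithium enolate of lactone 10 (not isolated) | C=C(CCC=C(C)C)[C@H]1C[C@H]([C@H]2OC(O[Li])=C[C@@H]2CCC3(C)OCCO3)C(C)=C(O[Si](C)(C)C(C)(C)C)C1 | intermediate
12 | (3S,4S,5S)-5-[(1S,5S)-3-{[tert-butyl(dimethyl)silyl]oxy}-2-methyl-5-(6-methylhepta-1,5-dien-2-yl)cyclohex-2-en-1-yl]-3-methyl-4-[2-(2-methyl-1,3-dioxolan-2-yl)ethyl]oxolan-2-one | C=C(CCC=C(C)C)[C@H]1C[C@H]([C@H]2OC(=O)[C@@H](C)[C@@H]2CCC3(C)OCCO3)C(C)=C(O[Si](C)(C)C(C)(C)C)C1 | intermediate
13 | (5S)-2-methyl-5-(6-methylhepta-1,5-dien-2-yl)-3-{(2S,3S,4S)-4-methyl-3-[2-(2-methyl-1,3-dioxolan-2-yl)ethyl]-5-oxooxolan-2-yl}cyclohex-2-en-1-one | C=C(CCC=C(C)C)[C@H]1CC(=C(C)C(=O)C1)[C@H]2OC(=O)[C@@H](C)[C@@H]2CCC3(C)OCCO3 | intermediate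
14 | potassium cross-conjugated dienolate of 13 (not isolated) | C=C(CCC=C(C)C)[C@H]1CC(=C(C)C(O[K])=C1)[C@H]2OC(=O)[C@@H](C)[C@@H]2CCC3(C)OCCO3 | intermediate
15 | (3S,4S,5S)-3-methyl-4-[2-(2-methyl-1,3-dioxolan-2-yl)ethyl]-5-[(5S)-2-methyl-5-(6-methylhepta-1,5-dien-2-yl)-3-(trifluoromethanesulfonyloxy)cyclohexa-1,3-dien-1-yl]oxolan-2-one | C=C(CCC=C(C)C)[C@H]1CC(=C(C)C(OS(=O)(=O)C(F)(F)F)=C1)[C@H]2OC(=O)[C@@H](C)[C@@H]2CCC3(C)OCCO3 | intermediate
16 | (3S,4S,5S)-3-methyl-4-[2-(2-methyl-1,3-dioxolan-2-yl)ethyl]-5-[(5S)-2-methyl-5-(6-methylhepta-1,5-dien-2-yl)cyclohexa-1,3-dien-1-yl]oxolan-2-one | C=C(CCC=C(C)C)[C@H]1CC(=C(C)C=C1)[C@H]2OC(=O)[C@@H](C)[C@@H]2CCC3(C)OCCO3 | intermediate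
17 | (3S,4S,5S)-3-methyl-5-[(5S)-2-methyl-5-(6-methylhepta-1,5-dien-2-yl)cyclohexa-1,3-dien-1-yl]-4-(3-oxobutyl)oxolan-2-one | C=C(CCC=C(C)C)[C@H]1CC(=C(C)C=C1)[C@H]2OC(=O)[C@@H](C)[C@@H]2CCC(C)=O | intermediate
18 | (3S,4S,5S)-4-(3-hydroxy-3-methyl-4-nitrobutyl)-3-methyl-5-[(5S)-2-methyl-5-(6-methylhepta-1,5-dien-2-yl)cyclohexa-1,3-dien-1-yl]oxolan-2-one (carbinol epimers) | C=C(CCC=C(C)C)[C@H]1CC(=C(C)C=C1)[C@H]2OC(=O)[C@@H](C)[C@@H]2CCC(C)(O)C[N+](=O)[O-] | intermediate
19 | trifluoroacetate of nitro alcohol 18 (not isolated) | C=C(CCC=C(C)C)[C@H]1CC(=C(C)C=C1)[C@H]2OC(=O)[C@@H](C)[C@@H]2CCC(C)(OC(=O)C(F)(F)F)C[N+](=O)[O-] | intermediate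
20 | (3S,4S,5S)-3-methyl-4-[(3E)-3-methyl-4-nitrobut-3-en-1-yl]-5-[(5S)-2-methyl-5-(6-methylhepta-1,5-dien-2-yl)cyclohexa-1,3-dien-1-yl]oxolan-2-one | C=C(CCC=C(C)C)[C@H]1CC(=C(C)C=C1)[C@H]2OC(=O)[C@@H](C)[C@@H]2CC/C(C)=C/[N+](=O)[O-] | intermediate
21 | nitro cycloadduct (1R): the skeleton of 23 with H and a nitro group on C1 in place of the ketone oxygen; nitro group syn to the C1′–C2′ bridge | C=C(CCC=C(C)C)[C@H]1C[C@@]23C(C)=C[C@@H]1[C@@H]([N+](=O)[O-])[C@]2(C)CC[C@H]1[C@H](C)C(=O)O[C@@H]13 | intermediate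
22 | potassium nitronate of 21 (not isolated) | C=C(CCC=C(C)C)[C@H]1C[C@@]23C(C)=C[C@@H]1C(=[N+]([O-])[O-])[C@]2(C)CC[C@H]1[C@H](C)C(=O)O[C@@H]13.[K+] | intermediate
23 | CNP0385704.1: bicyclo[2.2.2]oct-5-en-2-one (C1 ketone, C3=C4, bridgeheads C2 and C5) fused at C5–C10 to ring B with the trans 12,6-lactone; 2S,5R,6S,7S,10R,11S,2′S | C=C(CCC=C(C)C)[C@H]1C[C@@]23C(C)=C[C@@H]1C(=O)[C@]2(C)CC[C@H]1[C@H](C)C(=O)O[C@@H]13 | target

**Step count**

Total steps: 14. Longest linear sequence: 14 steps, from 1 to 23.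

**Steps most likely to fail**

1. Step 13. The cycloaddition has to join two fully substituted carbons and may be too slow below the temperature at which the cyclohexadiene begins to suffer 1,5-hydrogen shifts. Facial selectivity may also erode, because on the face anti to the side chain the tether must pass the C4 methyl group (allylic strain).

2. Step 4. The open and the compact transition states of the Mukaiyama–Michael addition lead to opposite configurations at C6, so simple diastereoselection may be poor or reversed. Fallback, from 4 back to 6, with C6 under reagent control: TBSOTf-promoted Michael addition of formaldehyde N,N-dimethylhydrazone, a neutral formyl anion equivalent (TBSOTf, then Et3N, CH2Cl2, −78 °C), should give, anti to the side chain, the hydrazone silyl enol ether F1. Hydrolysis of the hydrazone (CuCl2, pH 7 buffer, THF) would then give the aldehyde F2. Zinc-mediated asymmetric alkynylation with methyl propiolate (Me2Zn, the ProPhenol ligand enantiomer that delivers the (R)-carbinol, PhMe, 0 °C) would give the hydroxy ynoate F3. Semi-hydrogenation (H2, Pd/CaCO3 poisoned with Pb(OAc)2, quinoline, EtOAc) and spontaneous lactonisation of the (Z)-hydroxy enoate would return 6. The ring centre next to the aldehyde may epimerise without harm, because step 7 erases it.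

3. Step 11. The nitroaldol equilibrium with a ketone may lie on the side of the starting materials, and the adduct may revert or deconjugate in step 12. Fallback, from 17 directly to 23, with an enal as ketene equivalent: formyl-olefination with diethyl [2-(cyclohexylamino)vinyl]phosphonate (NaH, THF, 0–25 °C) should give the unsaturated N-cyclohexyl imine F4, hydrolysed in the same flask (aq. oxalic acid) to the enal F5. Me2AlCl (1.5 equiv) in CH2Cl2 at −78 to −20 °C should then promote the intramolecular Diels–Alder reaction of the enal to the formyl cycloadduct F6, with the same facial and tether control as in step 13. Copper-catalysed aerobic oxidative deformylation of this α-branched aldehyde (Cu(OAc)2 (10 mol %), 2,2′-bipyridine, DABCO, O2, DMF, 40 °C) would give 23.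

Further compounds
F1 | step 4 | N,N-dimethylhydrazone of (1S,5S)-3-{[tert-butyl(dimethyl)silyl]oxy}-2-methyl-5-(6-methylhepta-1,5-dien-2-yl)cyclohex-2-ene-1-carbaldehyde | C=C(CCC=C(C)C)[C@H]1C[C@H](C=NN(C)C)C(C)=C(O[Si](C)(C)C(C)(C)C)C1
F2 | step 4 | (1S,5S)-3-{[tert-butyl(dimethyl)silyl]oxy}-2-methyl-5-(6-methylhepta-1,5-dien-2-yl)cyclohex-2-ene-1-carbaldehyde | C=C(CCC=C(C)C)[C@H]1C[C@H](C=O)C(C)=C(O[Si](C)(C)C(C)(C)C)C1
F3 | step 4 | methyl (4R)-4-[(1S,5S)-3-{[tert-butyl(dimethyl)silyl]oxy}-2-methyl-5-(6-methylhepta-1,5-dien-2-yl)cyclohex-2-en-1-yl]-4-hydroxybut-2-ynoate | C=C(CCC=C(C)C)[C@H]1C[C@H]([C@@H](O)C#CC(=O)OC)C(C)=C(O[Si](C)(C)C(C)(C)C)C1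
F4 | step 11 | N-cyclohexyl imine of enal F5 (not isolated) | C=C(CCC=C(C)C)[C@H]1CC(=C(C)C=C1)[C@H]2OC(=O)[C@@H](C)[C@@H]2CC/C(C)=C/C=NC3CCCCC3
F5 | step 11 | (2E)-3-methyl-5-{(2S,3S,4S)-4-methyl-2-[(5S)-2-methyl-5-(6-methylhepta-1,5-dien-2-yl)cyclohexa-1,3-dien-1-yl]-5-oxooxolan-3-yl}pent-2-enal | C=C(CCC=C(C)C)[C@H]1CC(=C(C)C=C1)[C@H]2OC(=O)[C@@H](C)[C@@H]2CC/C(C)=C/C=O
F6 | step 11 | formyl cycloadduct: target skeleton with H and CHO at C1 instead of the ketone oxygen (either C1 epimer) | C=C(CCC=C(C)C)[C@H]1C[C@@]23C(C)=C[C@@H]1C(C=O)[C@]2(C)CC[C@H]1[C@H](C)C(=O)O[C@@H]13
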